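**Retrosynthetic overview**

1. Target numbering: C1 carries the guaiacyl ring, C2 and C3 the CH2OH carbons, C4 is the CH2, C4a lies next to the C5 methoxy and C8a next to C8–H. The last operations turn C4=O into CH2 and free the oxygens of a protected 4-oxo tetralin.
2. Key disconnection: ring B is cut at C1–C8a and C4–C4a. The strategy rests on the chain C1–C2–C3–C4 with its three trans stereocentres being an all-trans 2-aryl-3,4-bis(oxymethyl)cyclobutanone, and on the C5 methoxy beside C4a polarising an aryne, so a two-carbon ring expansion of the four-membered ketone builds ring B onto ring A.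
3. The cyclobutanone comes from a [2+2] of a chiral keteniminium (arylacetic amide of (2S,5S)-2,5-dimethylpyrrolidine) with an (E)-1,4-dioxybut-2-ene. Its two CH2O arms are then tied as an isopropylidene ketal, a tether that keeps the C2 and C3 arms diequatorial when C1 is protonated.
4. The aryne precursor (ring A) comes from 2,3,4-trihydroxybenzaldehyde: 4-O-benzylation, di-O-methylation, Dakin oxidation, carbamate-directed ortho-silylation, triflation.
5. Ring order: cyclobutane, then the dioxepane tether, then ring B; ring A and the guaiacyl ring are bought.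

Key step: step 11

Remark: the (2S,5S)-amine is assumed to steer the cycloaddition to the (3S,4S)-cyclobutanone; if the sense is the opposite one, the (2R,5R)-amine is used and nothing else changes.

**Route**

Step 1
Reactants: 1 2,3,4-trihydroxybenzaldehyde
Product: 2 4-(benzyloxy)-2,3-dihydroxybenzaldehyde
Conditions: BnBr (1.0 equiv), NaHCO3, NaI (cat.), DMF, 40 °C
Reagents that add atoms: benzyl bromide, BrCc1ccccc1
Why: Williamson etherification under bicarbonate should touch only the most acidic hydroxyl (para to the formyl group), because the 2-OH is held in a hydrogen bond to the carbonyl and the 3-OH is the least acidic.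

Step 2
Reactants: 2 4-(benzyloxy)-2,3-dihydroxybenzaldehyde
Product: 3 4-(benzyloxy)-2,3-dimethoxybenzaldehyde
Conditions: MeI, K2CO3, DMF, rt
Reagents that add atoms: iodomethane, CI
Why: Exhaustive Williamson methylation of the two remaining phenols.

Step 3
Reactants: 3 4-(benzyloxy)-2,3-dimethoxybenzaldehyde
Product: 5 4-(benzyloxy)-2,3-dimethoxyphenol, via aryl formate 4 (not isolated)
Conditions: mCPBA, CH2Cl2, 0 °C → rt; then K2CO3, MeOH, rt
Reagents that add atoms: mCPBA, O=C(OO)c1cccc(Cl)c1
Why: Dakin-type Baeyer–Villiger oxidation, in which the electron-rich aryl group migrates and the resulting formate is methanolysed to the phenol.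

Step 4
Reactants: 5 4-(benzyloxy)-2,3-dimethoxyphenol
Product: 6 4-(benzyloxy)-2,3-dimethoxyphenyl N-isopropylcarbamate
Conditions: i-PrNCO, Et3N (cat.), CH2Cl2, rt
Reagents that add atoms: isopropyl isocyanate, CC(C)N=C=O
Why: Addition of the phenol to the isocyanate gives a carbamate that directs metalation and is later removed under mild base.

Step 5
Reactants: 6 4-(benzyloxy)-2,3-dimethoxyphenyl N-isopropylcarbamate
Product: 10 4-(benzyloxy)-2,3-dimethoxy-6-(trimethylsilyl)phenyl N-isopropylcarbamate, via N-silyl carbamate 7 (not isolated), via aryllithium 8 (not isolated), via C-silylated N-silyl carbamate 9 (not isolated)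
Conditions: TBSOTf, TMEDA, Et2O, 0 °C → rt; n-BuLi, TMEDA, −78 °C; TMSCl, −78 °C → rt; NaHSO4 (aq)
Reagents that add atoms: chlorotrimethylsilane, C[Si](C)(C)Cl
Why: Directed ortho-metalation, in which the N-silylated carbamate guides lithiation to C6 (its only free ortho position), the aryllithium is silylated and the N–Si bond falls on acidic work-up.

Step 6
Reactants: 10 4-(benzyloxy)-2,3-dimethoxy-6-(trimethylsilyl)phenyl N-isopropylcarbamate
Product: 12 4-(benzyloxy)-2,3-dimethoxy-6-(trimethylsilyl)phenyl trifluoromethanesulfonate, via silylphenol 11 (not isolated)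
Conditions: DBU, Et2NH, MeCN, 40 °C; then PhNTf2, rt
Reagents that add atoms: N-phenylbis(trifluoromethanesulfonimide), O=S(=O)(N(c1ccccc1)S(=O)(=O)C(F)(F)F)C(F)(F)F
Why: E1cB cleavage of the secondary carbamate (isopropyl isocyanate trapped by Et2NH) and triflation of the phenoxide in the same flask should give the ortho-silylaryl triflate without isolating the silylphenol.

Step 7
Reactants: 13 (E)-but-2-ene-1,4-diol
Product: 14 (E)-1,4-bis[(tert-butyldimethylsilyl)oxy]but-2-ene
Conditions: TBSCl, imidazole, DMF, rt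
Reagents that add atoms: tert-butyldimethylsilyl chloride, CC(C)(C)[Si](C)(C)Cl
Why: Silyl ether formation protects both primary alcohols as bulky ethers that should not capture the keteniminium and that are removed later with acid.

Step 8
Reactants: 15 2-[4-(benzyloxy)-3-methoxyphenyl]acetic acid (commercial O-benzylhomovanillic acid); 16 (2S,5S)-2,5-dimethylpyrrolidine
Product: 18 2-[4-(benzyloxy)-3-methoxyphenyl]-1-[(2S,5S)-2,5-dimethylpyrrolidin-1-yl]ethan-1-one, via acid chloride 17 (not isolated)
Conditions: (COCl)2, DMF (cat.), CH2Cl2, 0 °C → rt; then 16, Et3N, CH2Cl2, 0 °C → rt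
Reagents that add atoms: none
Why: Amide formation through the acid chloride acylates the hindered secondary amine without touching its stereocentres.

Step 9
Reactants: 18 2-[4-(benzyloxy)-3-methoxyphenyl]-1-[(2S,5S)-2,5-dimethylpyrrolidin-1-yl]ethan-1-one; 14 (E)-1,4-bis[(tert-butyldimethylsilyl)oxy]but-2-ene
Product: 21 (2R,3S,4S)-2-[4-(benzyloxy)-3-methoxyphenyl]-3,4-bis{[(tert-butyldimethylsilyl)oxy]methyl}cyclobutan-1-one, via keteniminium triflate 19 (not isolated), via cyclobutaniminium triflate 20 (not isolated)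
Conditions: Tf2O, 2,4,6-collidine, 14 (2 equiv), ClCH2CH2Cl, −20 → 80 °C; then NaHCO3 (aq), rt
Reagents that add atoms: water, O
Why: Keteniminium–alkene [2+2] cycloaddition, in which the E-alkene geometry is kept (C3/C4 trans), the C2-symmetric pyrrolidine picks one enantiotopic alkene face (C3 and C4 absolute), the aryl-bearing C2 settles trans through the iminium–enamine equilibrium, and hydrolysis releases the ketone and the amine.

Step 10
Reactants: 21 (2R,3S,4S)-2-[4-(benzyloxy)-3-methoxyphenyl]-3,4-bis{[(tert-butyldimethylsilyl)oxy]methyl}cyclobutan-1-one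
Product: 23 (1S,7S,9R)-9-[4-(benzyloxy)-3-methoxyphenyl]-4,4-dimethyl-3,5-dioxabicyclo[5.2.0]nonan-8-one (the all-trans cyclobutanone with its two CH2O arms tied as isopropylidene ketal), via diol 22 (not isolated)
Conditions: HF (aq), MeCN, 0 °C → rt; then 2-methoxypropene, PPTS (cat.), 4 Å sieves, CH2Cl2, 0 °C → rt
Reagents that add atoms: 2-methoxypropene, COC(C)=C
Why: Acidic desilylation followed by acid-catalysed ketalisation with the enol ether should close the trans-fused 1,3-dioxepane, since the two trans arms on the puckered cyclobutane lie at a dihedral angle a seven-membered ring can span, and no stereocentre is made or touched.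

Step 11
Reactants: 23 (1S,7S,9R)-9-[4-(benzyloxy)-3-methoxyphenyl]-4,4-dimethyl-3,5-dioxabicyclo[5.2.0]nonan-8-one; 12 4-(benzyloxy)-2,3-dimethoxy-6-(trimethylsilyl)phenyl trifluoromethanesulfonate
Product: 26 (2S,3S,4R)-6-(benzyloxy)-4-[4-(benzyloxy)-3-methoxyphenyl]-2,3-bis(hydroxymethyl)-7,8-dimethoxy-3,4-dihydronaphthalen-1(2H)-one O,O'-isopropylidene ketal (ketone at C4 of the target numbering, dioxepane trans-fused on C2–C3), via aryne 24 (not isolated), via caesium benzocyclobutenoxide 25 (not isolated)
Conditions: 12 (1.3 equiv), CsF (3 equiv), MeCN, rt → 50 °C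
Reagents that add atoms: none
Why: CsF desilylates 12 to aryne 24 and forms the benzylic enolate of 23; the enolate carbon C1 adds to the aryne carbon remote from the flanking methoxy (C8a), the aryl anion left at C4a closes onto the strained carbonyl to benzocyclobutenoxide 25, and retro-aldol cleavage of the old C1–C4 bond opens both four-membered rings to the ortho-quinodimethane enolate of the six-membered ketone, which takes a proton at C1 from the medium. The closest known reaction type is aryne σ-insertion into the C(O)–Cα bond of α-aryl ketones and β-keto esters (acyl-alkylation) and the two-carbon ring expansion of cyclic ketone enolates with arynes; a cyclobutanone has not been used in it, but its strain should speed both the carbonyl addition and the fragmentation. Ring B closes by intermolecular C-arylation (C1–C8a) followed by 4-exo-trig addition (C4–C4a), the six-membered ring appearing when the bicyclic alkoxide fragments. The new stereocentre C1 is set by protonation of the planar carbon: the trans-fused dioxepane keeps the C2 and C3 arms pseudo-equatorial, so the proton should enter axially, antiperiplanar to the axial H on C2, leaving the aryl group equatorial and trans to C2. With free ether arms, allylic 1,2-strain against the C1 aryl would turn the C2 arm axial and protonation anti to it would give the 1,2-cis epimer, which is why the diol is tied. The step needs aryne regiocontrol (secured by the methoxy next to the anionic carbon), enolisation only on the benzylic side (the far more acidic α-H) and fragmentation only toward the doubly benzylic carbanion, while C2 and C3 are not touched.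

Step 12
Reactants: 26 (2S,3S,4R)-tetralone isopropylidene ketal
Product: 27 C4 carbinol of 26 (target numbering; either C4 epimer)
Conditions: NaBH4, MeOH–THF, 0 °C → rt
Reagents that add atoms: none
Why: Hydride reduction of the aryl ketone with NaBH4; the new carbinol centre is not controlled because it is removed in step 13.

Step 13
Reactants: 27 C4 carbinol of 26
Product: 29 (1R,2S,3S)-1-(4-hydroxy-3-methoxyphenyl)-2,3-bis(hydroxymethyl)-5,6-dimethoxy-1,2,3,4-tetrahydronaphthalen-7-ol (target), via bisphenol ketal 28 (not isolated)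
Conditions: H2 (3 atm), Pd/C, AcOH (cat.), MeOH–EtOAc, rt; then HCl (1 M aq), MeOH, rt
Reagents that add atoms: none
Why: Catalytic hydrogenolysis should cleave both aryl benzyl ethers and the benzylic C4–O bond (activated by the para hydroxyl and ortho methoxy of ring A), and dilute acid then hydrolyses the seven-membered ketal, conditions under which C1, C2 and C3 cannot epimerise.

**Compound list**

1 | 2,3,4-trihydroxybenzaldehyde | O=Cc1ccc(O)c(O)c1O | starting material
2 | 4-(benzyloxy)-2,3-dihydroxybenzaldehyde | O=Cc1ccc(OCc2ccccc2)c(O)c1O | intermediate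
3 | 4-(benzyloxy)-2,3-dimethoxybenzaldehyde | COc1c(OC)c(OCc2ccccc2)ccc1C=O | intermediate
4 | 4-(benzyloxy)-2,3-dimethoxyphenyl formate (not isolated) | COc1c(OC)c(OCc2ccccc2)ccc1OC=O | intermediate
5 | 4-(benzyloxy)-2,3-dimethoxyphenol | COc1c(OC)c(OCc2ccccc2)ccc1O | intermediate
6 | 4-(benzyloxy)-2,3-dimethoxyphenyl N-isopropylcarbamate | COc1c(OC)c(OCc2ccccc2)ccc1OC(=O)NC(C)C | intermediate
7 | N-(tert-butyldimethylsilyl) derivative of 6 (not isolated) | COc1c(OC)c(OCc2ccccc2)ccc1OC(=O)N(C(C)C)[Si](C)(C)C(C)(C)C | intermediate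
8 | 6-lithio derivative of 7 (not isolated) | COc1c(OC)c(OCc2ccccc2)cc([Li])c1OC(=O)N(C(C)C)[Si](C)(C)C(C)(C)C | intermediate
9 | 6-(trimethylsilyl) derivative of 7 (not isolated) | COc1c(OC)c(OCc2ccccc2)cc([Si](C)(C)C)c1OC(=O)N(C(C)C)[Si](C)(C)C(C)(C)C | intermediate
10 | 4-(benzyloxy)-2,3-dimethoxy-6-(trimethylsilyl)phenyl N-isopropylcarbamate | COc1c(OC)c(OCc2ccccc2)cc([Si](C)(C)C)c1OC(=O)NC(C)C | intermediate
11 | 4-(benzyloxy)-2,3-dimethoxy-6-(trimethylsilyl)phenol (not isolated) | COc1c(OC)c(OCc2ccccc2)cc([Si](C)(C)C)c1O | intermediate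
12 | 4-(benzyloxy)-2,3-dimethoxy-6-(trimethylsilyl)phenyl trifluoromethanesulfonate | COc1c(OC)c(OCc2ccccc2)cc([Si](C)(C)C)c1OS(=O)(=O)C(F)(F)F | intermediate
13 | (E)-but-2-ene-1,4-diol | OC/C=C/CO | starting material
14 | (E)-1,4-bis[(tert-butyldimethylsilyl)oxy]but-2-ene | CC(C)(C)[Si](C)(C)OC/C=C/CO[Si](C)(C)C(C)(C)C | intermediate
15 | 2-[4-(benzyloxy)-3-methoxyphenyl]acetic acid | COc1cc(CC(=O)O)ccc1OCc1ccccc1 | starting material
16 | (2S,5S)-2,5-dimethylpyrrolidine | C[C@H]1CC[C@H](C)N1 | starting material
17 | 2-[4-(benzyloxy)-3-methoxyphenyl]acetyl chloride (not isolated) | COc1cc(CC(=O)Cl)ccc1OCc1ccccc1 | intermediate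
18 | 2-[4-(benzyloxy)-3-methoxyphenyl]-1-[(2S,5S)-2,5-dimethylpyrrolidin-1-yl]ethan-1-one | C[C@H]1CC[C@H](C)N1C(=O)Cc1ccc(OCc2ccccc2)c(OC)c1 | intermediate
19 | aryl keteniminium triflate of 18 (not isolated) | C[C@H]1CC[C@H](C)[N+]1=C=Cc1ccc(OCc2ccccc2)c(OC)c1.[O-]S(=O)(=O)C(F)(F)F | intermediate
20 | (3S,4R)-cyclobutaniminium triflate, C2 epimers equilibrating (not isolated) | C[C@H]1CC[C@H](C)[N+]1=C2[C@H](CO[Si](C)(C)C(C)(C)C)[C@@H](CO[Si](C)(C)C(C)(C)C)C2c3ccc(OCc4ccccc4)c(OC)c3.[O-]S(=O)(=O)C(F)(F)F | intermediate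
21 | (2R,3S,4S)-2-[4-(benzyloxy)-3-methoxyphenyl]-3,4-bis{[(tert-butyldimethylsilyl)oxy]methyl}cyclobutan-1-one | O=C1[C@H](CO[Si](C)(C)C(C)(C)C)[C@@H](CO[Si](C)(C)C(C)(C)C)[C@@H]1c1ccc(OCc2ccccc2)c(OC)c1 | intermediate
22 | (2R,3S,4S)-2-[4-(benzyloxy)-3-methoxyphenyl]-3,4-bis(hydroxymethyl)cyclobutan-1-one (not isolated) | O=C1[C@H](CO)[C@@H](CO)[C@@H]1c1ccc(OCc2ccccc2)c(OC)c1 | intermediate
23 | (1S,7S,9R)-9-[4-(benzyloxy)-3-methoxyphenyl]-4,4-dimethyl-3,5-dioxabicyclo[5.2.0]nonan-8-one (key-step precursor) | O=C1[C@@H]2COC(C)(C)OC[C@H]2[C@@H]1c1ccc(OCc2ccccc2)c(OC)c1 | intermediate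
24 | 5-(benzyloxy)-3,4-dimethoxybenzyne (not isolated) | COC1=C(OC)C(OCc2ccccc2)=CC#C1 | intermediate
25 | caesium benzocyclobutenoxide, one of the two possible C1/C4 diastereomers drawn (not isolated) | [Cs+].[O-][C@]12c3c(OC)c(OC)c(OCc4ccccc4)cc3[C@@]1(c6ccc(OCc7ccccc7)c(OC)c6)[C@@H]5COC(C)(C)OC[C@@H]25 | intermediate
26 | (2S,3S,4R)-6-(benzyloxy)-4-[4-(benzyloxy)-3-methoxyphenyl]-2,3-bis(hydroxymethyl)-7,8-dimethoxy-3,4-dihydronaphthalen-1(2H)-one O,O'-isopropylidene ketal (key-step product) | COc1cc([C@@H]2c3cc(OCc4ccccc4)c(OC)c(OC)c3C(=O)[C@@H]3COC(C)(C)OC[C@@H]23)ccc1OCc1ccccc1 | intermediate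
27 | C4 carbinol of 26 (target numbering, both C4 epimers) | COc1cc([C@@H]2c3cc(OCc4ccccc4)c(OC)c(OC)c3C(O)[C@@H]3COC(C)(C)OC[C@@H]23)ccc1OCc1ccccc1 | intermediate
28 | (1R,2S,3S)-target as its 2,3-bis(hydroxymethyl) O,O'-isopropylidene ketal (not isolated) | COc1cc([C@@H]2c3cc(O)c(OC)c(OC)c3C[C@@H]3COC(C)(C)OC[C@@H]23)ccc1O | intermediate
29 | (1R,2S,3S)-1-(4-hydroxy-3-methoxyphenyl)-2,3-bis(hydroxymethyl)-5,6-dimethoxy-1,2,3,4-tetrahydronaphthalen-7-ol (CNP0197710.1) | COc1cc([C@@H]2c3cc(O)c(OC)c(OC)c3C[C@H](CO)[C@H]2CO)ccc1O | target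

**Step count and risks**

Total step count: 13. Longest linear sequence: 9 steps (steps 1–6, then 11–13).

Step 11 (ring expansion). The aryl anion may be protonated before it reaches the carbonyl, which gives plain α-arylation to a quaternary diaryl cyclobutanone. Fluoride or adventitious hydroxide may open the α-aryl cyclobutanone. The product enolate may capture a second aryne or lose the C3 oxygen by β-elimination. Facial control of the C1 protonation may be lower than planned. The fallback uses known stepwise chemistry, sets out from aldehyde 3 and ketone 23 and comes back at 26. Aldehyde 3 is oxidised (NaClO2, NaH2PO4, 2-methylbut-2-ene, t-BuOH–H2O) to 4-(benzyloxy)-2,3-dimethoxybenzoic acid F1. Iododecarboxylation (I2, K3PO4, MeCN, 100 °C) then gives 1-(benzyloxy)-4-iodo-2,3-dimethoxybenzene F2. Iodine–lithium exchange (n-BuLi, THF, −78 °C), transmetalation with CeCl3 and addition to 23 give the tertiary 1,2-diarylcyclobutanol F3. Oxidative ring expansion of F3 (AgNO3 cat., K2S2O8, CH2Cl2–H2O) proceeds through the alkoxy radical, β-scission toward the aryl-bearing carbon and cyclisation of the benzylic radical onto the free ortho position of the new aryl ketone, and should deliver 26.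

Step 9 (cycloaddition). The remote C2-symmetric amine may discriminate the enantiotopic faces of the acyclic E-alkene only weakly, so that the ketone forms with low enantiomeric purity. The fallback moves stereocontrol from induction to separation, sets out from acid chloride 17 and alkene 14 and comes back at 21. Acid chloride 17 and pyrrolidine give 2-[4-(benzyloxy)-3-methoxyphenyl]-1-(pyrrolidin-1-yl)ethan-1-one F4. The same Tf2O/collidine activation with 14 and hydrolysis give racemic all-trans ketone, that is 21 together with its (2S,3R,4R)-enantiomer F5. Preparative chromatography on a chiral stationary phase separates the two, and 21 goes on.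

Step 10 (tether). The mixed ketal may fail to close to the strained trans-fused seven-membered ring on the cyclobutane and stay as open bis-ketals, or the acid may ketalise the cyclobutanone carbonyl. The fallback closes the tether through silicon and moves ketal formation to the six-membered ring, sets out from diol 22 and comes back at 26. Diol 22 with t-Bu2Si(OTf)2 and 2,6-lutidine (CH2Cl2, 0 °C) gives the cyclic di-tert-butylsilylene (1S,7S,9R)-9-[4-(benzyloxy)-3-methoxyphenyl]-4,4-di-tert-butyl-3,5-dioxa-4-silabicyclo[5.2.0]nonan-8-one F6, whose longer Si–O bonds ease ring closure and which gives the same diequatorial lock. Ring expansion with 12 as in step 11 (the aryl–silicon bond next to the triflate should be attacked well before the hindered dialkoxysilane) gives the silylene-bridged tetralone F7. HF·pyridine (THF) frees (2S,3S,4R)-6-(benzyloxy)-4-[4-(benzyloxy)-3-methoxyphenyl]-2,3-bis(hydroxymethyl)-7,8-dimethoxy-3,4-dihydronaphthalen-1(2H)-one F8. Its trans-diequatorial diol is ketalised without strain (2,2-dimethoxypropane, PPTS, acetone) to 26.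

Further compounds
F1 | step 11 | 4-(benzyloxy)-2,3-dimethoxybenzoic acid | COc1c(OC)c(OCc2ccccc2)ccc1C(=O)O
F2 | step 11 | 1-(benzyloxy)-4-iodo-2,3-dimethoxybenzene | COc1c(OC)c(OCc2ccccc2)ccc1I
F3 | step 11 | 8-[4-(benzyloxy)-2,3-dimethoxyphenyl] tertiary cyclobutanol from 23 (carbinol configuration open) | OC1(c2c(OC)c(OC)c(OCc3ccccc3)cc2)[C@@H]2COC(C)(C)OC[C@H]2[C@@H]1c1ccc(OCc2ccccc2)c(OC)c1
F4 | step 9 | 2-[4-(benzyloxy)-3-methoxyphenyl]-1-(pyrrolidin-1-yl)ethan-1-one | COc1cc(CC(=O)N2CCCC2)ccc1OCc1ccccc1
F5 | step 9 | (2S,3R,4R)-2-[4-(benzyloxy)-3-methoxyphenyl]-3,4-bis{[(tert-butyldimethylsilyl)oxy]methyl}cyclobutan-1-one (enantiomer of 21) | O=C1[C@@H](CO[Si](C)(C)C(C)(C)C)[C@H](CO[Si](C)(C)C(C)(C)C)[C@H]1c1ccc(OCc2ccccc2)c(OC)c1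
F6 | step 10 | (1S,7S,9R)-9-[4-(benzyloxy)-3-methoxyphenyl]-4,4-di-tert-butyl-3,5-dioxa-4-silabicyclo[5.2.0]nonan-8-one | O=C1[C@@H]2CO[Si](C(C)(C)C)(C(C)(C)C)OC[C@H]2[C@@H]1c1ccc(OCc2ccccc2)c(OC)c1
F7 | step 10 | (2S,3S,4R)-tetralone of 26 with a di-tert-butylsilylene in place of the isopropylidene group | COc1cc([C@@H]2c3cc(OCc4ccccc4)c(OC)c(OC)c3C(=O)[C@@H]3CO[Si](C(C)(C)C)(C(C)(C)C)OC[C@@H]23)ccc1OCc1ccccc1
F8 | step 10 | (2S,3S,4R)-6-(benzyloxy)-4-[4-(benzyloxy)-3-methoxyphenyl]-2,3-bis(hydroxymethyl)-7,8-dimethoxy-3,4-dihydronaphthalen-1(2H)-one | COc1cc([C@@H]2c3cc(OCc4ccccc4)c(OC)c(OC)c3C(=O)[C@H](CO)[C@H]2CO)ccc1OCc1ccccc1
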